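At early times c_G still stands at its charge, so the question is how long it stays there.

    E + G → G + L (k1 = 2000 M⁻¹ h⁻¹, Ea1 = 47.0 kJ mol⁻¹)
    Z + Q + L → Q + D (k2 = 3330 M⁻² h⁻¹, Ea2 = 43.0 kJ mol⁻¹)
    G → X (k3 = 0.0452 h⁻¹, Ea3 = 108 kJ mol⁻¹)
    (constants at 20 °C)

- larch: E 0.050 M; Z 1.10 equiv; G 0.05 mol%; Q 2.5 mol%; temperature 20 °C; time 4.0 h
- cedar: E 0.050 M; Z 1.10 equiv; G 0.05 mol%; Q 2.5 mol%; temperature 30 °C; time 4.0 h

- all constants are for 20 °C and move with temperature by the activation energies

- which of these there is most of at the end, counted by the E in it, larch (L / D / E)
- which of these there is most of at the end, counted by the E in it, cedar (L / D / E)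
- final amount of the leader among these, as a percentage of the E charged, in larch
- final amount of the leader among these, as a percentage of the E charged, in cedar

I write k for the first step's constant and d for the third's. The first step uses up E and returns G, and the third step loses G at a rate that holds no other species. So c_G = c_G,start·exp(−d·t), and E decays by a pseudo-first-order law with the sinking constant k·c_G. At the start k·c_G is 0.0500 h⁻¹ in larch and 0.0945 h⁻¹ in cedar, while d is 0.0452 h⁻¹ in larch and 0.195 h⁻¹ in cedar.

Two extreme flasks can be solved in the head, each with c_G frozen. The E left after 4.0 h is then: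

- c_G frozen at its starting value: larch 81.9%, cedar 68.5%
- c_G frozen at its final value: larch 84.6%, cedar 84.1%

Since c_G falls steadily from the one value to the other, the real flasks lie between these. Larch has a narrow window and cedar a wide one, so I integrate. The working time of the catalyst is t_w = (1 − exp(−d·t))/d, and Θ is the starting k·c_G times t_w:

- larch: t_w = 3.66 h, Θ = 0.183, E left = exp(−Θ) = 83.3%
- cedar: t_w = 2.78 h, Θ = 0.262, E left = exp(−Θ) = 76.9%

This Θ, the catalyst dose, is what I carry forward. E, L and D share the charge, so L and D together hold 16.7% in larch and 23.1% in cedar, less than E in each flask. E leads in both.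

The forecast gives E at 83.3% for larch and E at 76.9% for cedar, the same as my reckoning. Its grounds: “the catalyst's shorter life cancels much of the gain”.

The simulation gives E at 83.3% in larch and E at 76.9% in cedar.

Read backwards, −ln of cedar's remainder is 0.263, against the dose 0.262. A neighbour of cedar is charged with 0.20 M of E, with equivalents, loadings, time and temperature held. Its c_G starts 4.00 times as high as in cedar and t_w stays 2.78 h, so its dose is 1.05, and exp(−Θ) leaves 35.0% of E. The simulation leaves 35.0% of E there, with L at 2.33%, and the leader of that neighbour is D at 62.7%.

The constants used here were chosen freely; what happens was integrated by code.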